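**Retrosynthetic overview**

1. Numbering: C1 (quaternary, CH3), C2 (CH2), C3 (OAc), C4 (OH, iPr), C5 (fusion H), C6 (O-aroyl), C7=C8(CH3), C9 (CH2), C10 (OH); α is the face of C1–CH3 and C5–H. The strategy rests on the cis C1–C5 fusion between the cyclopentane (C1–C5) and the cycloheptene (C1, C5–C10), flanked by oxygenated C10 and C6: it is read as the C1=C5 alkene of a cis-2-methylcyclohept-2-ene-1,4-diol.
2. Endgame: desilylation ⇐ C6 esterification ⇐ Luche reduction of a C6 enone ⇐ C7=C8(CH3) built on a C6 ketone; the 3α,4α-diol ⇐ OsO4 on a C3=C4 alkene ⇐ enol triflate of a C3 ketone.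
3. Five-membered ring ⇐ insertion of C4 (carrying isopropyl) between C3 and C5 of an α,α-dichlorocyclobutanone with 1-diazo-2-methylpropane, then dechlorination at C2.
4. Four-membered ring ⇐ dichloroketene [2+2] across C1=C5 of bis-silyl ether 8 (C2 to C1, C3 to C5), on the face opposite both silyloxy groups.
5. 8 ⇐ cyclohepta-1,3-diene via its endoperoxide, enantioselective Kornblum–DeLaMare opening, α-methylation and cis reduction. Ring order: seven (bought), four (step 8), five (step 11).

Key step: step 8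

Remark on the chemistry: bicyclic compounds are named with the local numbering above (not von Baeyer numbering), in which the target is (1S,3S,4R,5R,6S,10S), i.e. 3α-OAc, 4α-OH, 10α-OH, 6β-O-aroyl; C4 of 17/18 and C8 of 28 form as epimer mixtures that are erased later and are left open in the SMILES (TBS = tert-butyldimethylsilyl, TES = triethylsilyl, TMS = trimethylsilyl).

**Route**

Step 1
Reactants: 1 cyclohepta-1,3-diene
Product: 2 6,7-dioxabicyclo[3.2.2]non-8-ene (meso endoperoxide)
Conditions: O2, TPP (cat.), hν (visible), CH2Cl2, 0 °C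
Reagents that add atoms: dioxygen, O=O
Why: Singlet-oxygen [4+2] photooxygenation of the cisoid diene gives the bridged meso peroxide, which already holds the future C6 and C10 oxygens cis.

Step 2
Reactants: 2 meso endoperoxide
Product: 3 (R)-4-hydroxycyclohept-2-en-1-one
Conditions: O-acetylcupreine (5–10 mol %; or its pseudoenantiomer O-acetylcupreidine, whichever delivers the R enone), CH2Cl2, rt
Reagents that add atoms: none
Why: Enantioselective Kornblum–DeLaMare rearrangement, in which the chiral amine base removes one of the two enantiotopic bridgehead protons so that the untouched carbinol carbon (future C6) is obtained in one absolute configuration, to be checked by chiral HPLC before going on.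

Step 3
Reactants: 3 (R)-4-hydroxycyclohept-2-en-1-one
Product: 4 (R)-4-(triethylsilyloxy)cyclohept-2-en-1-one
Conditions: TESCl, imidazole, CH2Cl2, 0 °C
Reagents that add atoms: chlorotriethylsilane, CC[Si](Cl)(CC)CC
Why: Standard imidazole-mediated silylation protects the γ-hydroxyl as the acid-labile TES ether that is later removed selectively beside TBS.

Step 4
Reactants: 4 TES enone
Product: 5 (R)-2-iodo-4-(triethylsilyloxy)cyclohept-2-en-1-one
Conditions: I2, pyridine, CH2Cl2, 0 °C → rt
Reagents that add atoms: iodine, II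
Why: α-Iodination of the enone by the pyridine addition–iodination–elimination (Baylis–Hillman-type) sequence places iodine on the enone α-carbon, the future C1.

Step 5
Reactants: 5 α-iodoenone
Product: 6 (R)-2-methyl-4-(triethylsilyloxy)cyclohept-2-en-1-one
Conditions: SnMe4, Pd2(dba)3 (cat.), AsPh3, CuI, NMP, 60 °C
Reagents that add atoms: tetramethylstannane, C[Sn](C)(C)C
Why: Stille cross-coupling of the vinyl iodide installs the C1 methyl group under neutral conditions that spare the TES ether and the γ-stereocentre.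

Step 6
Reactants: 6 2-methyl enone
Product: 7 (1S,4R)-2-methyl-4-(triethylsilyloxy)cyclohept-2-en-1-ol (cis)
Conditions: NaBH4, CeCl3·7H2O, MeOH, −78 °C
Reagents that add atoms: none
Why: Luche 1,2-reduction, in which hydride should add to the carbonyl face opposite the C4 silyloxy group to give the cis-1,4 alcohol (future C10, target configuration); a minor trans isomer would be removed by chromatography.

Step 7
Reactants: 7 cis alcohol
Product: 8 (1S,4R)-1-(tert-butyldimethylsilyloxy)-2-methyl-4-(triethylsilyloxy)cyclohept-2-ene (cis)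
Conditions: TBSCl, imidazole, DMF, rt
Reagents that add atoms: tert-butyldimethylsilyl chloride, CC(C)(C)[Si](C)(C)Cl
Why: Imidazole-mediated silylation puts the robust TBS group on the oxygen (C10) that must last to the final step and completes the differentiated cis-bis-silyl ether.

Step 8
Reactants: 8 cis-bis-silyl ether; 9 trichloroacetyl chloride
Product: 11 cis-fused dichlorocyclobutanone (2,2-dichloro-1-methyl-10α-OTBS-6α-OTES-cis-bicyclo[5.2.0]nonan-3-one), via dichloroketene 10 (not isolated)
Conditions: Zn–Cu, Cl3CCOCl and POCl3 added slowly, Et2O, rt → 35 °C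
Reagents that add atoms: trichloroacetyl chloride 9, ClC(Cl)(Cl)C(Cl)=O (reacting as dichloroketene 10, O=C=C(Cl)Cl)
Why: Zinc dechlorinates 9 to dichloroketene, which adds to the only alkene of 8 in a concerted, asynchronous [π2s+π2a] cycloaddition (closest known reaction: dichloroketene addition to trisubstituted cycloalkenes under zinc/POCl3 conditions). The electrophilic ketene carbonyl carbon (C3) bonds to the less substituted C5 while positive charge builds at the methyl-bearing C1, which takes the CCl2 carbon (C2) and becomes the quaternary centre. The four-membered ring is closed by intermolecular addition of both new bonds (C1–C2 and C5–C3) to the same alkene face, so the ring fusion can only be cis. C1 and C5 are set by the face of attack: the silyloxy groups at C10 and C6 are cis and shield the α face, so the ketene should arrive on the β face, leaving C1–CH3 and C5–H α, syn to 10-OTBS as in the target. The step needs regio-, face- and chemoselectivity: the first follows from the alkene substitution, the second from the cis-1,4-bis(silyloxy) pattern, and the third from the use of silyl rather than alkyl ethers, whose oxygens do not attack the ketene, with POCl3 tying up ZnCl2 so that the TES ether survives.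

Step 9
Reactants: 12 isobutyraldehyde; 13 p-toluenesulfonyl hydrazide
Product: 14 isobutyraldehyde tosylhydrazone
Conditions: MeOH, rt
Reagents that add atoms: p-toluenesulfonyl hydrazide 13, Cc1ccc(cc1)S(=O)(=O)NN
Why: Condensation of the aldehyde with the sulfonyl hydrazide gives the crystalline tosylhydrazone, a storable precursor of the diazoalkane.

Step 10
Reactants: 14 tosylhydrazone
Product: 16 1-diazo-2-methylpropane (cold Et2O solution), via sodium tosylhydrazonate 15 (not isolated)
Conditions: NaOMe (1.0 equiv), MeOH; dry in vacuo; 90–120 °C, 0.1 mmHg, trap at −78 °C, take up in Et2O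
Reagents that add atoms: none
Why: Bamford–Stevens fragmentation by vacuum pyrolysis of the dry sodium salt expels sulfinate, and the volatile diazoalkane distils into the cold trap before it can lose nitrogen; it is used at once.

Step 11
Reactants: 11 dichlorocyclobutanone; 16 1-diazo-2-methylpropane
Product: 17 2,2-dichloro-4-isopropyl-1-methyl-10α-OTBS-6α-OTES-cis-bicyclo[5.3.0]decan-3-one (C4 epimers)
Conditions: 16 (excess), Et2O, MeOH (cat.), −40 → 0 °C
Reagents that add atoms: 1-diazo-2-methylpropane 16, CC(C)C=[N+]=[N-]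
Why: Büchner–Curtius–Schlotterbeck-type ring expansion, in which the diazo carbon adds to the strained, chlorine-activated carbonyl C3 and the non-halogenated C5 migrates with retention (the CCl2 carbon does not), inserting C4 with its isopropyl between C3 and C5; the less electrophilic cyclopentanone should not homologate further.

Step 12
Reactants: 17 dichlorocyclopentanone
Product: 18 4-isopropyl-1-methyl-10α-OTBS-6α-OTES-cis-bicyclo[5.3.0]decan-3-one (C4 epimers)
Conditions: Zn–Cu, NH4Cl, MeOH, rt
Reagents that add atoms: none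
Why: Zinc reduction of the α,α-dichloro ketone through zinc enolates replaces both chlorines at C2 by hydrogen under nearly neutral conditions that spare both silyl ethers.

Step 13
Reactants: 18 C3 ketone
Product: 19 4-isopropyl-1-methyl-10α-OTBS-6α-OTES-cis-bicyclo[5.3.0]dec-3-en-3-yl trifluoromethanesulfonate
Conditions: Tf2O, 2,6-di-tert-butyl-4-methylpyridine, CH2Cl2, 0 °C → rt
Reagents that add atoms: trifluoromethanesulfonic anhydride, O=S(=O)(OS(=O)(=O)C(F)(F)F)C(F)(F)F
Why: O-Triflation of the ketone with Tf2O and a hindered pyridine base gives the enol triflate, and loss of the C4 methine proton should be favoured because it leads to the more stable tetrasubstituted C3=C4 isomer, as is usual for 2-alkylcyclopentanones under these conditions.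

Step 14
Reactants: 19 enol triflate
Product: 20 4-isopropyl-1-methyl-10α-OTBS-6α-OTES-cis-bicyclo[5.3.0]dec-3-ene
Conditions: Pd(OAc)2 (cat.), PPh3, HCO2H, Bu3N, DMF, 60 °C
Reagents that add atoms: none
Why: Palladium-catalysed formate reduction of the enol triflate (oxidative addition, formate exchange, decarboxylation, reductive elimination) replaces OTf by H without moving the C3=C4 double bond.

Step 15
Reactants: 20 C3=C4 alkene
Product: 21 4β-isopropyl-1-methyl-10α-OTBS-6α-OTES-cis-bicyclo[5.3.0]decane-3α,4α-diol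
Conditions: OsO4 (cat.), NMO, acetone/H2O, rt
Reagents that add atoms: osmium tetroxide, O=[Os](=O)(=O)=O; N-methylmorpholine N-oxide, C[N+]1([O-])CCOCC1; water, O
Why: Upjohn dihydroxylation, in which OsO4 adds suprafacially to the cyclopentene from its convex α face (that of C5–H and C1–CH3, away from the cis-fused seven-membered ring), setting C3 (S) and C4 (R) as the cis-diol with isopropyl β.

Step 16
Reactants: 21 diol
Product: 22 3α-acetoxy-4α-hydroxy-4β-isopropyl-1-methyl-10α-OTBS-6α-OTES-cis-bicyclo[5.3.0]decane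
Conditions: Ac2O, pyridine, DMAP (cat.), CH2Cl2, rt
Reagents that add atoms: acetic anhydride, CC(=O)OC(C)=O
Why: DMAP-catalysed acetylation takes only the secondary C3 alcohol, since the tertiary C4 alcohol next to isopropyl is far too hindered.

Step 17
Reactants: 22 acetate
Product: 23 3α-acetoxy-4β-isopropyl-1-methyl-10α-OTBS-cis-bicyclo[5.3.0]decane-4α,6α-diol
Conditions: PPTS (cat.), MeOH/CH2Cl2, 0 °C
Reagents that add atoms: none
Why: Acid-catalysed methanolysis cleaves the triethylsilyl ether much faster than the hindered TBS ether at neopentyl C10 and frees only the C6 alcohol.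

Step 18
Reactants: 23 C6 alcohol
Product: 24 3α-acetoxy-4α-hydroxy-4β-isopropyl-1-methyl-10α-OTBS-cis-bicyclo[5.3.0]decan-6-one
Conditions: Dess–Martin periodinane, NaHCO3, CH2Cl2, rt
Reagents that add atoms: none
Why: Dess–Martin oxidation under buffered conditions turns the C6 carbinol of unwanted configuration into the ketone without enolising C5 or dehydrating the β-hydroxy ketone.

Step 19
Reactants: 24 β-hydroxy ketone
Product: 25 3α-acetoxy-4β-isopropyl-1-methyl-10α-OTBS-4α-OTMS-cis-bicyclo[5.3.0]decan-6-one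
Conditions: TMSOTf, 2,6-lutidine, CH2Cl2, −78 → 0 °C
Reagents that add atoms: trimethylsilyl trifluoromethanesulfonate, C[Si](C)(C)OS(=O)(=O)C(F)(F)F
Why: Silyl triflate/hindered-base silylation caps the tertiary C4 alcohol so that the later basic steps cannot start a retro-aldol cleavage of C4–C5, while lutidine at low temperature should not enol-silylate the ketone.

Step 20
Reactants: 25 C6 ketone
Product: 27 3α-acetoxy-4β-isopropyl-1-methyl-10α-OTBS-4α-OTMS-cis-bicyclo[5.3.0]dec-7-en-6-one, via C6–C7 trimethylsilyl enol ether 26 (not isolated)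
Conditions: LiHMDS, TMSCl, THF, −78 °C; then Pd(OAc)2, MeCN, rt
Reagents that add atoms: none
Why: Kinetic deprotonation at the C7 methylene (not at the hindered C5 methine, so the ring-fusion centre is never enolised) with in situ silylation, then Saegusa–Ito oxidation of the crude enol ether, gives the C7=C8 enone.

Step 21
Reactants: 27 enone
Product: 29 3α-acetoxy-4β-isopropyl-1,8-dimethyl-10α-OTBS-4α-OTMS-cis-bicyclo[5.3.0]dec-7-en-6-one, via 8-methyl trimethylsilyl enol ether 28 (not isolated)
Conditions: Me2CuLi (MeLi, CuI), TMSCl, THF, −78 °C; then Pd(OAc)2, MeCN, rt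
Reagents that add atoms: lithium dimethylcuprate (from methyllithium and CuI), C[Cu-]C.[Li+]
Why: Gilman cuprate 1,4-addition puts the methyl group on C8 and TMSCl traps the C6–C7 enolate regiospecifically, and a second Saegusa–Ito oxidation (β-hydride loss from C8) restores the enone as the C7=C8(CH3) unit of the target.

Step 22
Reactants: 29 β-methyl enone
Product: 30 3α-acetoxy-4β-isopropyl-1,8-dimethyl-10α-OTBS-4α-OTMS-cis-bicyclo[5.3.0]dec-7-en-6β-ol
Conditions: NaBH4, CeCl3·7H2O, MeOH, −78 °C
Reagents that add atoms: none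
Why: Luche 1,2-reduction, in which hydride should attack C6 from the α face, anti to the fully substituted C4 and its β-isopropyl group on the neighbouring ring-fusion carbon, giving the 6β (6S) allylic alcohol and so inverting C6 relative to the peroxide-derived oxygen.

Step 23
Reactants: 31 4-hydroxybenzoic acid
Product: 33 4-(tert-butyldimethylsilyloxy)benzoic acid, via bis-silylated ester 32 (not isolated)
Conditions: TBSCl (2.2 equiv), imidazole, DMF, rt; then AcOH/THF/H2O, rt
Reagents that add atoms: tert-butyldimethylsilyl chloride, CC(C)(C)[Si](C)(C)Cl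
Why: Both OH groups are silylated and the very labile silyl ester is then hydrolysed selectively, leaving the phenol as its TBS ether.

Step 24
Reactants: 30 allylic alcohol; 33 4-(tert-butyldimethylsilyloxy)benzoic acid
Product: 34 3α-acetoxy-4β-isopropyl-1,8-dimethyl-10α-OTBS-4α-OTMS-cis-bicyclo[5.3.0]dec-7-en-6β-yl 4-(tert-butyldimethylsilyloxy)benzoate
Conditions: DCC, DMAP, CH2Cl2, rt
Reagents that add atoms: 4-(tert-butyldimethylsilyloxy)benzoic acid 33, OC(=O)c1ccc(O[Si](C)(C)C(C)(C)C)cc1
Why: Steglich esterification acylates the only free hydroxyl, the secondary allylic C6–OH, under neutral conditions that do not ionise the allylic system.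

Step 25
Reactants: 34 fully protected diester
Product: 35 target, (1S,3S,4R,5R,6S,10S)-3-acetoxy-4,10-dihydroxy-4-isopropyl-1,8-dimethyl-cis-bicyclo[5.3.0]dec-7-en-6-yl 4-hydroxybenzoate
Conditions: HF·pyridine, pyridine, THF, 0 °C → rt
Reagents that add atoms: none
Why: Buffered fluoride desilylation removes the two TBS ethers (C10 and phenol) and the tertiary TMS ether, while the acetate and the aryl ester, both stable to HF·pyridine, stay in place.

**Compound list**

1 | cyclohepta-1,3-diene | C1=CC=CCCC1 | starting material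
2 | 6,7-dioxabicyclo[3.2.2]non-8-ene (meso) | C1=C[C@@H]2CCC[C@H]1OO2 | intermediate
3 | (R)-4-hydroxycyclohept-2-en-1-one | O=C1C=C[C@H](O)CCC1 | intermediate
4 | (R)-4-(triethylsilyloxy)cyclohept-2-en-1-one | O=C1C=C[C@H](O[Si](CC)(CC)CC)CCC1 | intermediate
5 | (R)-2-iodo-4-(triethylsilyloxy)cyclohept-2-en-1-one | O=C1C(I)=C[C@H](O[Si](CC)(CC)CC)CCC1 | intermediate
6 | (R)-2-methyl-4-(triethylsilyloxy)cyclohept-2-en-1-one | O=C1C(C)=C[C@H](O[Si](CC)(CC)CC)CCC1 | intermediate
7 | (1S,4R)-2-methyl-4-(triethylsilyloxy)cyclohept-2-en-1-ol (cis) | CC1=C[C@H](O[Si](CC)(CC)CC)CCC[C@@H]1O | intermediate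
8 | (1S,4R)-1-(tert-butyldimethylsilyloxy)-2-methyl-4-(triethylsilyloxy)cyclohept-2-ene (cis; C10 TBS ether, C6 TES ether) | CC1=C[C@H](O[Si](CC)(CC)CC)CCC[C@@H]1O[Si](C)(C)C(C)(C)C | intermediate
9 | trichloroacetyl chloride | ClC(Cl)(Cl)C(Cl)=O | starting material
10 | dichloroketene (not isolated) | O=C=C(Cl)Cl | intermediate
11 | 2,2-dichloro-1-methyl-10α-(tert-butyldimethylsilyloxy)-6α-(triethylsilyloxy)-cis-bicyclo[5.2.0]nonan-3-one (C3 bonded to C5; four-membered ring on the β face) | C[C@@]12[C@@H](O[Si](C)(C)C(C)(C)C)CCC[C@@H](O[Si](CC)(CC)CC)[C@@H]1C(=O)C2(Cl)Cl | intermediate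
12 | isobutyraldehyde | CC(C)C=O | starting material
13 | p-toluenesulfonyl hydrazide | Cc1ccc(cc1)S(=O)(=O)NN | starting material
14 | isobutyraldehyde tosylhydrazone | CC(C)/C=N/NS(=O)(=O)c1ccc(C)cc1 | intermediate
15 | sodium salt of tosylhydrazone 14 (not isolated) | CC(C)/C=N/[N-]S(=O)(=O)c1ccc(C)cc1.[Na+] | intermediate
16 | 1-diazo-2-methylpropane | CC(C)C=[N+]=[N-] | intermediate
17 | 2,2-dichloro-4-isopropyl-1-methyl-10α-(tert-butyldimethylsilyloxy)-6α-(triethylsilyloxy)-cis-bicyclo[5.3.0]decan-3-one (C4 epimers) | C[C@@]12[C@@H](O[Si](C)(C)C(C)(C)C)CCC[C@@H](O[Si](CC)(CC)CC)[C@@H]1C(C(C)C)C(=O)C2(Cl)Cl | intermediate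
18 | 4-isopropyl-1-methyl-10α-(tert-butyldimethylsilyloxy)-6α-(triethylsilyloxy)-cis-bicyclo[5.3.0]decan-3-one (C4 epimers) | C[C@@]12[C@@H](O[Si](C)(C)C(C)(C)C)CCC[C@@H](O[Si](CC)(CC)CC)[C@@H]1C(C(C)C)C(=O)C2 | intermediate
19 | 4-isopropyl-1-methyl-10α-(tert-butyldimethylsilyloxy)-6α-(triethylsilyloxy)-cis-bicyclo[5.3.0]dec-3-en-3-yl trifluoromethanesulfonate | C[C@@]12[C@@H](O[Si](C)(C)C(C)(C)C)CCC[C@@H](O[Si](CC)(CC)CC)[C@@H]1C(C(C)C)=C(OS(=O)(=O)C(F)(F)F)C2 | intermediate
20 | 4-isopropyl-1-methyl-10α-(tert-butyldimethylsilyloxy)-6α-(triethylsilyloxy)-cis-bicyclo[5.3.0]dec-3-ene | C[C@@]12[C@@H](O[Si](C)(C)C(C)(C)C)CCC[C@@H](O[Si](CC)(CC)CC)[C@@H]1C(C(C)C)=CC2 | intermediate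
21 | 4β-isopropyl-1-methyl-10α-(tert-butyldimethylsilyloxy)-6α-(triethylsilyloxy)-cis-bicyclo[5.3.0]decane-3α,4α-diol | O[C@H]1C[C@]2(C)[C@@H](O[Si](C)(C)C(C)(C)C)CCC[C@@H](O[Si](CC)(CC)CC)[C@@H]2[C@]1(O)C(C)C | intermediate
22 | 3α-acetoxy-4α-hydroxy-4β-isopropyl-1-methyl-10α-(tert-butyldimethylsilyloxy)-6α-(triethylsilyloxy)-cis-bicyclo[5.3.0]decane | CC(=O)O[C@H]1C[C@]2(C)[C@@H](O[Si](C)(C)C(C)(C)C)CCC[C@@H](O[Si](CC)(CC)CC)[C@@H]2[C@]1(O)C(C)C | intermediate
23 | 3α-acetoxy-4β-isopropyl-1-methyl-10α-(tert-butyldimethylsilyloxy)-cis-bicyclo[5.3.0]decane-4α,6α-diol | CC(=O)O[C@H]1C[C@]2(C)[C@@H](O[Si](C)(C)C(C)(C)C)CCC[C@@H](O)[C@@H]2[C@]1(O)C(C)C | intermediate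
24 | 3α-acetoxy-4α-hydroxy-4β-isopropyl-1-methyl-10α-(tert-butyldimethylsilyloxy)-cis-bicyclo[5.3.0]decan-6-one | CC(=O)O[C@H]1C[C@]2(C)[C@@H](O[Si](C)(C)C(C)(C)C)CCCC(=O)[C@@H]2[C@]1(O)C(C)C | intermediate
25 | 3α-acetoxy-4β-isopropyl-1-methyl-10α-(tert-butyldimethylsilyloxy)-4α-(trimethylsilyloxy)-cis-bicyclo[5.3.0]decan-6-one | CC(=O)O[C@H]1C[C@]2(C)[C@@H](O[Si](C)(C)C(C)(C)C)CCCC(=O)[C@@H]2[C@]1(O[Si](C)(C)C)C(C)C | intermediate
26 | C6–C7 trimethylsilyl enol ether of 25 (6-OTMS, dec-6-ene; not isolated) | CC(=O)O[C@H]1C[C@]2(C)[C@@H](O[Si](C)(C)C(C)(C)C)CCC=C(O[Si](C)(C)C)[C@@H]2[C@]1(O[Si](C)(C)C)C(C)C | intermediate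
27 | 3α-acetoxy-4β-isopropyl-1-methyl-10α-(tert-butyldimethylsilyloxy)-4α-(trimethylsilyloxy)-cis-bicyclo[5.3.0]dec-7-en-6-one | CC(=O)O[C@H]1C[C@]2(C)[C@@H](O[Si](C)(C)C(C)(C)C)CC=CC(=O)[C@@H]2[C@]1(O[Si](C)(C)C)C(C)C | intermediate
28 | 8-methyl C6–C7 trimethylsilyl enol ether (6-OTMS, dec-6-ene; C8 epimers; not isolated) | CC(=O)O[C@H]1C[C@]2(C)[C@@H](O[Si](C)(C)C(C)(C)C)CC(C)C=C(O[Si](C)(C)C)[C@@H]2[C@]1(O[Si](C)(C)C)C(C)C | intermediate
29 | 3α-acetoxy-4β-isopropyl-1,8-dimethyl-10α-(tert-butyldimethylsilyloxy)-4α-(trimethylsilyloxy)-cis-bicyclo[5.3.0]dec-7-en-6-one | CC(=O)O[C@H]1C[C@]2(C)[C@@H](O[Si](C)(C)C(C)(C)C)CC(C)=CC(=O)[C@@H]2[C@]1(O[Si](C)(C)C)C(C)C | intermediate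
30 | 3α-acetoxy-4β-isopropyl-1,8-dimethyl-10α-(tert-butyldimethylsilyloxy)-4α-(trimethylsilyloxy)-cis-bicyclo[5.3.0]dec-7-en-6β-ol | CC(=O)O[C@H]1C[C@]2(C)[C@@H](O[Si](C)(C)C(C)(C)C)CC(C)=C[C@H](O)[C@@H]2[C@]1(O[Si](C)(C)C)C(C)C | intermediate
31 | 4-hydroxybenzoic acid | OC(=O)c1ccc(O)cc1 | starting material
32 | tert-butyldimethylsilyl 4-(tert-butyldimethylsilyloxy)benzoate (not isolated) | CC(C)(C)[Si](C)(C)OC(=O)c1ccc(O[Si](C)(C)C(C)(C)C)cc1 | intermediate
33 | 4-(tert-butyldimethylsilyloxy)benzoic acid | OC(=O)c1ccc(O[Si](C)(C)C(C)(C)C)cc1 | intermediate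
34 | 3α-acetoxy-4β-isopropyl-1,8-dimethyl-10α-(tert-butyldimethylsilyloxy)-4α-(trimethylsilyloxy)-cis-bicyclo[5.3.0]dec-7-en-6β-yl 4-(tert-butyldimethylsilyloxy)benzoate | CC(=O)O[C@H]1C[C@]2(C)[C@@H](O[Si](C)(C)C(C)(C)C)CC(C)=C[C@H](OC(=O)c3ccc(O[Si](C)(C)C(C)(C)C)cc3)[C@@H]2[C@]1(O[Si](C)(C)C)C(C)C | intermediate
35 | (1S,3S,4R,5R,6S,10S)-3-acetoxy-4,10-dihydroxy-4-isopropyl-1,8-dimethyl-cis-bicyclo[5.3.0]dec-7-en-6-yl 4-hydroxybenzoate (CNP0146780.2) | CC(=O)O[C@H]1C[C@]2(C)[C@@H](O)CC(C)=C[C@H](OC(=O)c3ccc(O)cc3)[C@@H]2[C@]1(O)C(C)C | target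

**Step count and risks**

Total step count: 25. Longest linear sequence: 22 (steps 1–8, 11–22, 24, 25); steps 9–10 and step 23 are side branches.

Most likely to fail:

1. Step 8 (key cycloaddition). The alkene is inductively deactivated by two allylic C–O bonds and crowded at C1, so the cycloaddition may be slow; over long reaction times zinc chloride and the acid chloride can strip the TES ether, and any approach syn to the silyloxy groups would erode facial selectivity. Fallback, setting out from 8: a keteniminium [2+2] with the salt made from N,N-dimethylacetamide, Tf2O and 2,4,6-collidine (ClCH2CH2Cl, reflux). This more electrophilic ketene equivalent needs no zinc and should add with the same regiochemistry (iminium carbon to C5) and face, giving the cyclobutaniminium triflate F1. Aqueous NaHCO3 hydrolyses it to the chlorine-free cis-fused cyclobutanone F2. Addition of 2-methyl-1-(phenylseleno)propyllithium (from 1,1-bis(phenylseleno)-2-methylpropane and n-BuLi, THF, −78 °C) gives the β-hydroxy selenide F3. Se-methylation (MeI, AgBF4) then triggers a semipinacol ring enlargement in which the more substituted C5 is expected to migrate, so C4 with its isopropyl again lands between C3 and C5. This gives ketone 18, where the route is rejoined (steps 11 and 12 are skipped).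

2. Step 11 (ring expansion with the branched diazoalkane). The insertion is well established for α,α-dichlorocyclobutanones with diazomethane; with the bulkier, thermally labile 1-diazo-2-methylpropane the reagent may decompose (1,2-hydrogen shift, azine formation) faster than it adds to the hindered carbonyl, or the adduct may close to an oxirane instead of migrating. Fallback, setting out from 11: diazomethane (Et2O/MeOH, 0 °C) gives the 2,2-dichlorocyclopentanone F4 without the isopropyl group. Because C2 carries no hydrogen, this ketone can only enolise toward C4; its lithium enolate (LiHMDS, THF, −78 °C) adds to acetone to give the aldol F5. Zn–Cu/NH4Cl removes the chlorines to give the β-hydroxy ketone F6, and Burgess dehydration gives the isopropylidene ketone F7. Lithium–ammonia reduction of this enone forms the C3–C4 enolate regiospecifically and PhNTf2 traps it as enol triflate 19, where the route is rejoined; this path also removes the regiochemical question of step 13.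

3. Step 13 (regioselective enol triflate). Proton loss may occur at the C2 methylene instead of the C4 methine and give the C2=C3 triflate, and Tf2O may attack the TES ether. Fallback, setting out from 18: equilibrating enolisation with bromomagnesium diisopropylamide (Et2O, rt; then TMSCl, Et3N, HMPA) gives the tetrasubstituted C3=C4 trimethylsilyl enol ether F8, which can be purified from its C2=C3 isomer. MeLi (THF, 0 °C) regenerates the lithium enolate without scrambling and PhNTf2 gives 19, where the route is rejoined. The regiochemical decision is thus moved to an isolable, separable enol derivative and Tf2O is avoided.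

**Further compounds**

F1 | step 8 | N,N-dimethyl cyclobutaniminium triflate (1-methyl-10α-OTBS-6α-OTES-cis-bicyclo[5.2.0]nonan-3-iminium, C3 bonded to C5) | C[C@@]12[C@@H](O[Si](C)(C)C(C)(C)C)CCC[C@@H](O[Si](CC)(CC)CC)[C@@H]1C(=[N+](C)C)C2.[O-]S(=O)(=O)C(F)(F)F
F2 | step 8 | 1-methyl-10α-(tert-butyldimethylsilyloxy)-6α-(triethylsilyloxy)-cis-bicyclo[5.2.0]nonan-3-one (C3 bonded to C5) | C[C@@]12[C@@H](O[Si](C)(C)C(C)(C)C)CCC[C@@H](O[Si](CC)(CC)CC)[C@@H]1C(=O)C2
F3 | step 8 | 3-hydroxy-3-[2-methyl-1-(phenylseleno)propyl] derivative of F2 (β-hydroxy selenide, diastereomers) | C[C@@]12[C@@H](O[Si](C)(C)C(C)(C)C)CCC[C@@H](O[Si](CC)(CC)CC)[C@@H]1C(O)(C([Se]c3ccccc3)C(C)C)C2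
F4 | step 11 | 2,2-dichloro-1-methyl-10α-(tert-butyldimethylsilyloxy)-6α-(triethylsilyloxy)-cis-bicyclo[5.3.0]decan-3-one | C[C@@]12[C@@H](O[Si](C)(C)C(C)(C)C)CCC[C@@H](O[Si](CC)(CC)CC)[C@@H]1CC(=O)C2(Cl)Cl
F5 | step 11 | 2,2-dichloro-4-(2-hydroxypropan-2-yl)-1-methyl-10α-(tert-butyldimethylsilyloxy)-6α-(triethylsilyloxy)-cis-bicyclo[5.3.0]decan-3-one (C4 epimers) | C[C@@]12[C@@H](O[Si](C)(C)C(C)(C)C)CCC[C@@H](O[Si](CC)(CC)CC)[C@@H]1C(C(C)(C)O)C(=O)C2(Cl)Cl
F6 | step 11 | 4-(2-hydroxypropan-2-yl)-1-methyl-10α-(tert-butyldimethylsilyloxy)-6α-(triethylsilyloxy)-cis-bicyclo[5.3.0]decan-3-one (C4 epimers) | C[C@@]12[C@@H](O[Si](C)(C)C(C)(C)C)CCC[C@@H](O[Si](CC)(CC)CC)[C@@H]1C(C(C)(C)O)C(=O)C2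
F7 | step 11 | 4-isopropylidene-1-methyl-10α-(tert-butyldimethylsilyloxy)-6α-(triethylsilyloxy)-cis-bicyclo[5.3.0]decan-3-one | C[C@@]12[C@@H](O[Si](C)(C)C(C)(C)C)CCC[C@@H](O[Si](CC)(CC)CC)[C@@H]1C(=C(C)C)C(=O)C2
F8 | step 13 | 4-isopropyl-1-methyl-10α-(tert-butyldimethylsilyloxy)-6α-(triethylsilyloxy)-3-(trimethylsilyloxy)-cis-bicyclo[5.3.0]dec-3-ene | C[C@@]12[C@@H](O[Si](C)(C)C(C)(C)C)CCC[C@@H](O[Si](CC)(CC)CC)[C@@H]1C(C(C)C)=C(O[Si](C)(C)C)C2
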